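The early readings tell you how long these flasks need, so take the runs and the question first.

| flask | substrate | first nucleophile | second nucleophile | capture agent | temperature | remark | time |
|---|---|---|---|---|---|---|---|
| dawn | 0.10 M | 0.24 M | 1 M | 4 mM | 65 °C | run made earlier |  |
| autumn | 0.15 M | 0.24 M | 1 M | 4 mM | 78 °C | run made earlier |  |
| winter | 0.20 M | 0.24 M | 1 M | 8 mM | 65 °C | run made earlier |  |
| Monday's | 0.20 M | 0.240 M | 1.00 M | 4.00 mM | 85 °C |  | 6.0 min |
| Friday's | 0.20 M | 0.240 M | 1.00 M | 4.00 mM |  | at 70 °C until 2.0 min, from then on at 85 °C | 6.0 min |
| Tuesday's | 0.20 M | 0.240 M | 1.00 M | 4.00 mM | 70 °C |  | 6.0 min |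

| run | time / min | target / % | other capture product / % | trapped intermediate / % |
|---|---|---|---|---|
| dawn | 1.33 | 27 | 37 | 0 |
| dawn | 2.50 | 34 | 52 | 0 |
| dawn | 5.00 | 40 | 57 | 1 |
| dawn | 10.0 | 41 | 61 | 0 |
| dawn | 20.0 | 39 | 61 | 2 |
| autumn | 0.667 | 30 | 46 | 0 |
| autumn | 2.00 | 39 | 60 | 0 |
| autumn | 3.00 | 39 | 60 | 0 |
| autumn | 5.00 | 37 | 63 | 0 |
| autumn | 8.00 | 41 | 60 | 1 |
| winter | 1.33 | 23 | 34 | 1 |
| winter | 2.50 | 31 | 51 | 2 |
| winter | 5.00 | 39 | 60 | 0 |
| winter | 10.0 | 38 | 60 | 1 |
| winter | 20.0 | 39 | 63 | 0 |

(readings scatter by 1.5 percentage points)

- the numbers in the tables scatter by 1.5 percentage points (one standard deviation)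
- a reading or a percentage of target counts all its forms, free or not

1. which flask leads in share of target in all that became target or other capture product or trapped intermediate ("all alike" within 1.5 percentage points) (Monday's / Friday's / Tuesday's / all alike)
2. share of target in all that became target or other capture product or trapped intermediate, Monday's
3. share of target in all that became target or other capture product or trapped intermediate, Friday's
4. share of target in all that became target or other capture product or trapped intermediate, Tuesday's

At 1.33 min the dawn run reads 64.0 % of its substrate as target and other capture product, which, taken as a first-order loss, is a reading of 0.768 /min. Even at that run's 65 °C, 6.0 min holds 4.61 lifetimes, leaving about 0.997 %. So you are asking for a final split.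

Suppose each nucleophile captures in proportion to its concentration. Winter's last readings average 38.7 % target and 61.0 % other capture product. Take each c(nucleophile) as its charge minus half of what its product consumed. This gives the selectivity factor 2.96: target over other capture product, divided by mean c(first nucleophile) over mean c(second nucleophile). Autumn, at 78 °C, reads 2.89. These two runs also differ in substrate and capture agent, but I see no drift between them, so I hold the factor, though 85 °C lies beyond the runs.

Monday's, Friday's and Tuesday's share one charge. The bare charges give a share of 41.5 %. Mean concentrations then give a ratio of 0.623, so my estimate for each of these flasks is a share of 38.4 %.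

The forecast said 39.2 %, 39.3 % and 39.3 %, all alike, since “a temperature switch should change nothing”. Its Tuesday's figure stands 0.9 percentage points above mine.

The flasks give 37.6 %, 38.3 % and 38.4 %: all alike.

    substrate → open intermediate (k = 0.0190 /s, Ea = 87.0 kJ/mol)
    first nucleophile + open intermediate → target (k = 0.490 /M/s, Ea = 66.0 kJ/mol)
    second nucleophile + open intermediate → other capture product (k = 0.170 /M/s, Ea = 68.0 kJ/mol)
    open intermediate + capture agent → trapped intermediate (k = 0.00360 /M/s, Ea = 58.0 kJ/mol)
    second nucleophile + target ⇌ idle adduct, settled at all times (K = 0.820 /M, ΔH = −63.0 kJ/mol)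
    (constants at 70 °C)

Now give Tuesday's flask 0.41 M of first nucleophile, hold its other charges and its time, and keep the selectivity factor at 2.96. The bare charges give 54.8 %. The mean concentrations give a ratio of 1.10, hence a share of 52.4 %. That flask gives 52.4 %, and target, all its forms counted, at 52.4 %, now stands above other capture product, at 47.5 %.

(The data come from a simulation with constants of no real substance, and the scatter is random.)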